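In this closed, stirred vessel at constant temperature, starting material and coupling partner meet on a free catalyst and give target, with second substrate charged beside them.

common to all: starting material 0.25 M; free catalyst 0.21 mM

|  | coupling partner | second substrate | temperature | remark | time |
|---|---|---|---|---|---|
| summer | 0.64 M | 0.050 M | 0 °C | run made earlier |  |
| autumn | 1 M | 0.050 M | 11 °C | run made earlier |  |
| dawn | 1.8 M | 0.050 M | 0 °C | run made earlier |  |
| Wednesday's | 0.500 M | 0.0500 M | 5 °C |  | 3.0 h |
| Monday's | 2.00 M | 0.0500 M | 5 °C |  | 1.5 h |

| run | time / min | target / % |
|---|---|---|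
| summer | 8.00 | 4.0 |
| summer | 15.0 | 6.2 |
| summer | 25.0 | 9.1 |
| summer | 50.0 | 16.6 |
| summer | 90.0 | 25.4 |
| autumn | 8.00 | 8.9 |
| autumn | 25.0 | 20.5 |
| autumn | 40.0 | 27.0 |
| autumn | 60.0 | 32.6 |
| autumn | 90.0 | 37.6 |
| dawn | 8.00 | 8.6 |
| dawn | 25.0 | 25.0 |
| dawn | 40.0 | 36.0 |
| dawn | 60.0 | 45.6 |
| dawn | 90.0 | 57.2 |

(scatter of a reading: 0.3 percentage points)

* the flask that ends with the higher amount of target, in percent of the starting material charged, or "neither" when 2 percentage points or less lies between them (Wednesday's / Monday's / neither)
* final target, as a percentage of the starting material charged, in Wednesday's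
* final target, as a percentage of the starting material charged, in Monday's

- the analysis behind the earlier runs scatters by 0.3 percentage points, standard deviation

I build the flask one process at a time, reckoning with the logarithm of charged over remaining starting material. With the main step alone and coupling partner held, a pseudo-first-order picture, that logarithm climbs straight with time. Add first-order catalyst death and it bends towards a ceiling.

The summer run shows the bend: over 25.0 min and twice that time the logarithm reads 0.0954 and 0.182, a factor of 1.91. So the death constant reads 0.00410 min⁻¹, roughly, given the scatter, and the ceiling per molar of coupling partner reads 1.53 M⁻¹. The slopes of the autumn run read a death constant of 0.0187 min⁻¹ and a ceiling per molar of 0.579 M⁻¹.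

Going 0.455 of the way between them on logarithms, I get a death constant of 0.00817 min⁻¹ at 5 °C and 0.984 M⁻¹ for the reach: the main-step constant at full catalyst, per molar of coupling partner, divided by the death constant, so that time drops out.

With the main step alone I reckon 51.5% in Wednesday's and 76.5% in Monday's. Adding catalyst death, my reckoning drops to 31.5% and 64.1%. Then I let second substrate take its own amount of coupling partner, and I commit to 28.9% and 63.2%, Monday's higher.

The forecast says Monday's, with 38% and 56%, and notes: “The curves also sag beyond substrate depletion, which points to catalyst death.” It stands above my Wednesday's figure and below my Monday's.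

The flask gives 28.3% in Wednesday's and 64.1% in Monday's, so Monday's ends higher.

    coupling partner ⇌ dormant form (K = 0.910, k = 2.51 × 10⁻⁵ s⁻¹, Ea = 102 kJ mol⁻¹, ΔH = −20.0 kJ mol⁻¹)
    free catalyst → spent catalyst (k = 1.41 × 10⁻⁴ s⁻¹, Ea = 82.0 kJ mol⁻¹)
    second substrate + coupling partner + free catalyst → free catalyst + second product (k = 5.12 M⁻² s⁻¹, Ea = 45.0 kJ mol⁻¹)
    starting material + coupling partner + free catalyst → free catalyst + target (k = 0.734 M⁻² s⁻¹, Ea = 35.0 kJ mol⁻¹)
    (constants at 5 °C)

In Monday's at 1.50 h, the half-life of starting material by the main step is 1.7 h, and that of free catalyst by death is shorter at 1.4 h. Their ratio, 0.803, is the gain in the logarithm still open from that moment if coupling partner is held at its level then, and my reach on the coupling partner and free catalyst then present gives 0.722. For a flask like Monday's with 1.3 × 10⁻⁴ M of free catalyst, I scale the reach with the catalyst charge and get 46.1%; the flask gives 47.5%.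

All runs are calculated for substances that don't exist; the scatter is artificial.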